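**Retrosynthetic overview**

1. The target is read as catechin-(4α→8)-catechin-(4α→8)-catechin-(4α→8)-epicatechin (units 1 to 4 from the top). The last disconnections are the nineteen benzyl ethers and the C2–H/C3–OH pair of unit 1, which comes from syn hydration of a flav-2-ene on the face opposite the C4 aryl group.
2. Feature carrying the strategy: ring C of unit 1 (O1, C2, C3, C4, C4a, C8a) is the reduced form of a 2-aryl benzopyrylium ion whose electrophilic C4 is the interflavan carbon bonded to C8 of unit 2.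
3. Key disconnection: C4(unit 1)–C8(unit 2) together with O1–C2 of ring C of unit 1, leading back to a 2-hydroxychalcone (from 2,4,6-trihydroxybenzaldehyde and 3,4-bis(benzyloxy)acetophenone) and the perbenzylated trimer of units 2 to 4.
4. The trimer comes from penta-O-benzyl-(−)-epicatechin (unit 4) and two rounds of Lewis-acid coupling with a C4 ether made from (+)-catechin (unit 3, then unit 2), each followed by O-benzylation. Rings C of units 2 to 4 are taken from the chiral pool, so ring C of unit 1 is the only ring built, and it is built last.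

Key step: step 11

Assumption: the (R)-enantiomer of the phosphoric acid is taken as the one whose ion pair leaves open the C4 face leading to the 4α-aryl configuration; if a trial on 7 shows the opposite sense, the (S)-enantiomer replaces it with no other change.

**Route**

Step 1
Reactants: 1 2,4,6-trihydroxybenzaldehyde
Product: 2 4,6-bis(benzyloxy)-2-hydroxybenzaldehyde
Conditions: BnBr (2.05 equiv), K2CO3 (2.2 equiv), DMF, 0 °C to rt
Reagents that add atoms: benzyl bromide, BrCc1ccccc1
Why: Williamson ether synthesis under weak base, in which the 4-OH and one ortho-OH are alkylated while the remaining ortho-OH, held in a hydrogen bond to the aldehyde, should stay free.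

Step 2
Reactants: 2 4,6-bis(benzyloxy)-2-hydroxybenzaldehyde; 3 1-[3,4-bis(benzyloxy)phenyl]ethanone
Product: 4 (E)-3-[2-hydroxy-4,6-bis(benzyloxy)phenyl]-1-[3,4-bis(benzyloxy)phenyl]prop-2-en-1-one
Conditions: KOH (6 equiv), EtOH/H2O, rt to 45 °C; then AcOH to pH 6, 0 °C
Reagents that add atoms: none
Why: Claisen–Schmidt condensation, in which the enolate of the only enolisable partner 3 adds to the aldehyde of 2 and elimination of hydroxide gives the conjugated E-enone, the mild acetic acid quench avoiding premature ring closure.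

Step 3
Reactants: 5 (−)-epicatechin
Product: 6 5,7,3',4'-tetra-O-benzyl-(−)-epicatechin
Conditions: BnBr (4.4 equiv), K2CO3 (5 equiv), DMF, 0 °C to rt, Ar
Reagents that add atoms: benzyl bromide, BrCc1ccccc1
Why: Williamson ether synthesis in which K2CO3 deprotonates only the four phenols, so the secondary 3-OH stays free and C2 is not epimerised at room temperature.

Step 4
Reactants: 6 5,7,3',4'-tetra-O-benzyl-(−)-epicatechin
Product: 7 3,5,7,3',4'-penta-O-benzyl-(−)-epicatechin
Conditions: NaH, BnBr, n-Bu4NI (cat.), DMF, 0 °C to rt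
Reagents that add atoms: benzyl bromide, BrCc1ccccc1
Why: Williamson ether synthesis of the secondary alkoxide formed with NaH; with no phenoxide left, base-induced opening of ring C and loss of the C2 configuration cannot occur.

Step 5
Reactants: 8 (+)-catechin
Product: 9 5,7,3',4'-tetra-O-benzyl-(+)-catechin
Conditions: BnBr (4.4 equiv), K2CO3 (5 equiv), DMF, 0 °C to rt, Ar
Reagents that add atoms: benzyl bromide, BrCc1ccccc1
Why: Williamson ether synthesis of the four phenols under weak base, which leaves the secondary 3-OH free and does not touch C2 or C3.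

Step 6
Reactants: 9 5,7,3',4'-tetra-O-benzyl-(+)-catechin
Product: 10 (2R,3S,4S)-5,7-bis(benzyloxy)-2-[3,4-bis(benzyloxy)phenyl]-4-(2-ethoxyethoxy)chroman-3-ol
Conditions: DDQ (2 equiv), 2-ethoxyethanol (5 equiv), CH2Cl2, rt
Reagents that add atoms: 2-ethoxyethanol, CCOCCO
Why: Oxidative C4 functionalisation (benzylic hydride abstraction by DDQ from the electron-rich 5,7-dialkoxychroman and capture of the C4 cation by the alcohol), which leaves C2 and C3 untouched; the ether is drawn as the 4β epimer expected from attack anti to the 2-aryl group, and either epimer would serve because C4 is ionised again in steps 7 and 9.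

Step 7
Reactants: 10 the catechin C4 ether; 7 3,5,7,3',4'-penta-O-benzyl-(−)-epicatechin
Product: 11 5,7,3',4'-tetra-O-benzylcatechin-(4α→8)-penta-O-benzylepicatechin (free 3-OH on unit 3)
Conditions: 10 added slowly to 7 (4 equiv), Me3SiOTf (20 mol%), CH2Cl2, −78 °C; then sat. aq NaHCO3
Reagents that add atoms: none
Why: Lewis-acid-mediated Friedel–Crafts alkylation of the SN1 type, in which Me3SiOTf ionises the C4 ether to the benzylic cation stabilised by the 5- and 7-oxygens, C8 of 7 (less hindered than C6, which lies between two benzyloxy groups) attacks on the face anti to the C3 hydroxyl to give the 3,4-trans (4α) bond usual for catechin C4 cations, and the excess of 7 suppresses self-condensation of 10.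

Step 8
Reactants: 11 dimer with free 3-OH on unit 3
Product: 12 penta-O-benzylcatechin-(4α→8)-penta-O-benzylepicatechin (deca-O-benzyl dimer; C8 of unit 3 free)
Conditions: NaH, BnBr, n-Bu4NI (cat.), DMF, 0 °C to rt
Reagents that add atoms: benzyl bromide, BrCc1ccccc1
Why: Williamson ether synthesis of the only free hydroxyl, which removes the one protic group of the nucleophile and touches no stereocentre.

Step 9
Reactants: 10 the catechin C4 ether; 12 deca-O-benzyl dimer
Product: 13 tetra-O-benzylcatechin-(4α→8)-penta-O-benzylcatechin-(4α→8)-penta-O-benzylepicatechin (free 3-OH on unit 2)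
Conditions: 10 added slowly to 12 (3 equiv, excess recovered), Me3SiOTf (20 mol%), CH2Cl2, −78 °C; then sat. aq NaHCO3
Reagents that add atoms: none
Why: Second Friedel–Crafts alkylation by the catechin C4 cation, which should again add anti to the C3 hydroxyl (4α) and at C8 of unit 3, the only free arene position of 12 that is flanked by the tied-back ring oxygen instead of two benzyloxy groups.

Step 10
Reactants: 13 trimer with free 3-OH on unit 2
Product: 14 perbenzylated units 2 to 4 (pentadeca-O-benzyl trimer; C8 of unit 2 free)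
Conditions: NaH, BnBr, n-Bu4NI (cat.), DMF, 0 °C to rt
Reagents that add atoms: benzyl bromide, BrCc1ccccc1
Why: Williamson ether synthesis of the single secondary alkoxide, with no base-sensitive group present, so that the nucleophile of the key step carries no protic group.

Step 11
Reactants: 4 the 2-hydroxychalcone; 14 pentadeca-O-benzyl trimer
Product: 16 4-aryl-flav-2-ene of unit 1 bonded through C4 (4α) to C8 of unit 2 of the perbenzylated trimer, via flavylium phosphate 15 (not isolated)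
Conditions: 4 (1.0 equiv) added over several hours to 14 (1.3 equiv), (R)-3,3'-bis(2,4,6-triisopropylphenyl)-1,1'-binaphthyl-2,2'-diyl hydrogen phosphate (20 mol%), 5 Å MS, PhMe, 0 °C to rt, Ar
Reagents that add atoms: none
Why: The phosphoric acid protonates the enone of 4, which lowers the Cα–Cβ bond order so that the E alkene can rotate to Z, the phenol oxygen then attacks the carbonyl carbon (6-exo-trig closure of ring C, forming O1–C2), and loss of water, taken up by the sieves, leaves the aromatic 5,7,3',4'-tetrakis(benzyloxy)flavylium ion as a contact ion pair with the chiral phosphate, 15. C8 of unit 2 of 14 attacks C4 of this ion in a Friedel–Crafts alkylation (forming C4–C8), and transfer of the C8 proton to the phosphate gives the neutral 4H-chromene 16 and returns the acid. The closest known reaction types are the acid-mediated C4 arylation of flavylium ions generated from 2-hydroxychalcones by phloroglucinol-type arenes and chiral-phosphate-controlled additions to benzopyrylium ion pairs. The ion is planar and achiral, so C4 is the only stereocentre formed, and its configuration is fixed by the face that the 2,4,6-triisopropylphenyl groups of the phosphate leave open, with the stereocentres of 14 acting as a second, weaker control element (matched pairing assumed). The step needs C4 over C2 attack, C8 over C6 attack and monoarylation: C2 is shielded by its aryl group, C8 of unit 2 sits between one benzyloxy group and the tied-back ring oxygen whereas each free C6 of 14 lies between two benzyloxy groups, and the excess of 14 with slow addition of 4 keeps 16 from reacting again. The benzyl ether on O7 of unit 2 rules out ketal formation at C2, so the C2=C3 enol ether survives for step 12.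

Step 12
Reactants: 16 flav-2-ene of unit 1 bonded to the perbenzylated trimer
Product: 18 nonadeca-O-benzyl tetramer (free 3-OH on unit 1), via C3 alkylborane 17 (not isolated)
Conditions: BH3·THF (3 equiv), THF, 0 °C to rt; then 3 M NaOH, 30% H2O2, 0 °C to rt
Reagents that add atoms: hydrogen peroxide, OO
Why: Hydroboration–oxidation of the cyclic enol ether, in which boron adds to C3 (β to O1) and hydrogen to C2 syn on the face opposite the pseudoaxial C4 aryl group, and oxidation with retention sets C2 (R, 2α-aryl) and C3 (S, 3β-OH) of unit 1 trans to each other.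

Step 13
Reactants: 18 nonadeca-O-benzyl tetramer
Product: 19 catechin-(4α→8)-catechin-(4α→8)-catechin-(4α→8)-epicatechin (CNP0236700.7)
Conditions: H2 (1 atm), Pd(OH)2 on carbon, THF/MeOH/H2O, rt; filtration, lyophilisation
Reagents that add atoms: none
Why: Catalytic hydrogenolysis of the nineteen benzyl ethers under neutral conditions, which should leave the ring C ethers, the interflavan C–C bonds and all stereocentres untouched, as is usual for benzylated procyanidins.

**Compound list**

1 | 2,4,6-trihydroxybenzaldehyde | O=Cc1c(O)cc(O)cc1O | starting material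
2 | 4,6-bis(benzyloxy)-2-hydroxybenzaldehyde | O=Cc1c(O)cc(OCc2ccccc2)cc1OCc1ccccc1 | intermediate
3 | 1-[3,4-bis(benzyloxy)phenyl]ethanone | CC(=O)c1ccc(OCc2ccccc2)c(OCc2ccccc2)c1 | starting material
4 | (E)-3-[2-hydroxy-4,6-bis(benzyloxy)phenyl]-1-[3,4-bis(benzyloxy)phenyl]prop-2-en-1-one | O=C(/C=C/c1c(O)cc(OCc2ccccc2)cc1OCc1ccccc1)c1ccc(OCc2ccccc2)c(OCc2ccccc2)c1 | intermediate
5 | (−)-epicatechin, (2R,3R) | O[C@@H]1Cc2c(O)cc(O)cc2O[C@@H]1c1ccc(O)c(O)c1 | starting material
6 | 5,7,3',4'-tetra-O-benzyl-(−)-epicatechin, (2R,3R), free 3-OH | c1c(OCc3ccccc3)cc(OCc3ccccc3)c2c1O[C@H](c1ccc(OCc3ccccc3)c(OCc3ccccc3)c1)[C@H](O)C2 | intermediate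
7 | 3,5,7,3',4'-penta-O-benzyl-(−)-epicatechin, (2R,3R) | c1c(OCc3ccccc3)cc(OCc3ccccc3)c2c1O[C@H](c1ccc(OCc3ccccc3)c(OCc3ccccc3)c1)[C@H](OCc3ccccc3)C2 | intermediate
8 | (+)-catechin, (2R,3S) | O[C@H]1Cc2c(O)cc(O)cc2O[C@@H]1c1ccc(O)c(O)c1 | starting material
9 | 5,7,3',4'-tetra-O-benzyl-(+)-catechin, (2R,3S), free 3-OH | c1ccccc1COc1cc(OCc3ccccc3)c2c(c1)O[C@H](c1ccc(OCc3ccccc3)c(OCc3ccccc3)c1)[C@@H](O)C2 | intermediate
10 | (2R,3S,4S)-5,7-bis(benzyloxy)-2-[3,4-bis(benzyloxy)phenyl]-4-(2-ethoxyethoxy)chroman-3-ol (4β ether, free 3-OH) | c1ccccc1COc1cc(OCc3ccccc3)c2c(c1)O[C@H](c1ccc(OCc3ccccc3)c(OCc3ccccc3)c1)[C@@H](O)[C@H]2OCCOCC | intermediate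
11 | 5,7,3',4'-tetra-O-benzylcatechin-(4α→8)-penta-O-benzylepicatechin, free 3-OH on unit 3 | c1ccccc1COc1cc(OCc3ccccc3)c2c(c1)O[C@H](c1ccc(OCc3ccccc3)c(OCc3ccccc3)c1)[C@@H](O)[C@@H]2c1c(OCc3ccccc3)cc(OCc3ccccc3)c2c1O[C@H](c1ccc(OCc3ccccc3)c(OCc3ccccc3)c1)[C@H](OCc3ccccc3)C2 | intermediate
12 | penta-O-benzylcatechin-(4α→8)-penta-O-benzylepicatechin (deca-O-benzyl dimer, units 3 and 4) | c1ccccc1COc1cc(OCc3ccccc3)c2c(c1)O[C@H](c1ccc(OCc3ccccc3)c(OCc3ccccc3)c1)[C@@H](OCc3ccccc3)[C@@H]2c1c(OCc3ccccc3)cc(OCc3ccccc3)c2c1O[C@H](c1ccc(OCc3ccccc3)c(OCc3ccccc3)c1)[C@H](OCc3ccccc3)C2 | intermediate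
13 | tetra-O-benzylcatechin-(4α→8)-penta-O-benzylcatechin-(4α→8)-penta-O-benzylepicatechin, free 3-OH on unit 2 | c1ccccc1COc1cc(OCc3ccccc3)c2c(c1)O[C@H](c1ccc(OCc3ccccc3)c(OCc3ccccc3)c1)[C@@H](O)[C@@H]2c1c(OCc3ccccc3)cc(OCc3ccccc3)c2c1O[C@H](c1ccc(OCc3ccccc3)c(OCc3ccccc3)c1)[C@@H](OCc3ccccc3)[C@@H]2c1c(OCc3ccccc3)cc(OCc3ccccc3)c2c1O[C@H](c1ccc(OCc3ccccc3)c(OCc3ccccc3)c1)[C@H](OCc3ccccc3)C2 | intermediate
14 | perbenzylated units 2 to 4 (pentadeca-O-benzyl catechin-(4α→8)-catechin-(4α→8)-epicatechin), C8 of unit 2 free | c1ccccc1COc1cc(OCc3ccccc3)c2c(c1)O[C@H](c1ccc(OCc3ccccc3)c(OCc3ccccc3)c1)[C@@H](OCc3ccccc3)[C@@H]2c1c(OCc3ccccc3)cc(OCc3ccccc3)c2c1O[C@H](c1ccc(OCc3ccccc3)c(OCc3ccccc3)c1)[C@@H](OCc3ccccc3)[C@@H]2c1c(OCc3ccccc3)cc(OCc3ccccc3)c2c1O[C@H](c1ccc(OCc3ccccc3)c(OCc3ccccc3)c1)[C@H](OCc3ccccc3)C2 | intermediate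
15 | 5,7-bis(benzyloxy)-2-[3,4-bis(benzyloxy)phenyl]chromenylium (R)-3,3'-bis(2,4,6-triisopropylphenyl)-1,1'-binaphthyl-2,2'-diyl phosphate, formed in the flask and not isolated (the R axis of the anion is given by the name only) | c1ccccc1COc1cc(OCc3ccccc3)c2ccc(-c4ccc(OCc3ccccc3)c(OCc3ccccc3)c4)[o+]c2c1.[O-]P1(=O)Oc2c(-c3c(C(C)C)cc(C(C)C)cc3C(C)C)cc4ccccc4c2-c5c(O1)c(-c6c(C(C)C)cc(C(C)C)cc6C(C)C)cc7ccccc57 | intermediate
16 | tetramer flav-2-ene: 5,7-bis(benzyloxy)-2-[3,4-bis(benzyloxy)phenyl]-4H-chromene (unit 1) bonded at C4 (α) to C8 of unit 2 of 14 | c1ccccc1COc1cc(OCc3ccccc3)c2c(c1)OC(c1ccc(OCc3ccccc3)c(OCc3ccccc3)c1)=C[C@@H]2c1c(OCc3ccccc3)cc(OCc3ccccc3)c2c1O[C@H](c1ccc(OCc3ccccc3)c(OCc3ccccc3)c1)[C@@H](OCc3ccccc3)[C@@H]2c1c(OCc3ccccc3)cc(OCc3ccccc3)c2c1O[C@H](c1ccc(OCc3ccccc3)c(OCc3ccccc3)c1)[C@@H](OCc3ccccc3)[C@@H]2c1c(OCc3ccccc3)cc(OCc3ccccc3)c2c1O[C@H](c1ccc(OCc3ccccc3)c(OCc3ccccc3)c1)[C@H](OCc3ccccc3)C2 | intermediate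
17 | C3 alkylborane of the tetramer (BH2 on C3β of unit 1, H on C2β), formed in the flask and not isolated | c1ccccc1COc1cc(OCc3ccccc3)c2c(c1)O[C@H](c1ccc(OCc3ccccc3)c(OCc3ccccc3)c1)[C@@H](B)[C@@H]2c1c(OCc3ccccc3)cc(OCc3ccccc3)c2c1O[C@H](c1ccc(OCc3ccccc3)c(OCc3ccccc3)c1)[C@@H](OCc3ccccc3)[C@@H]2c1c(OCc3ccccc3)cc(OCc3ccccc3)c2c1O[C@H](c1ccc(OCc3ccccc3)c(OCc3ccccc3)c1)[C@@H](OCc3ccccc3)[C@@H]2c1c(OCc3ccccc3)cc(OCc3ccccc3)c2c1O[C@H](c1ccc(OCc3ccccc3)c(OCc3ccccc3)c1)[C@H](OCc3ccccc3)C2 | intermediate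
18 | nonadeca-O-benzyl catechin-(4α→8)-catechin-(4α→8)-catechin-(4α→8)-epicatechin, free 3-OH on unit 1 | c1ccccc1COc1cc(OCc3ccccc3)c2c(c1)O[C@H](c1ccc(OCc3ccccc3)c(OCc3ccccc3)c1)[C@@H](O)[C@@H]2c1c(OCc3ccccc3)cc(OCc3ccccc3)c2c1O[C@H](c1ccc(OCc3ccccc3)c(OCc3ccccc3)c1)[C@@H](OCc3ccccc3)[C@@H]2c1c(OCc3ccccc3)cc(OCc3ccccc3)c2c1O[C@H](c1ccc(OCc3ccccc3)c(OCc3ccccc3)c1)[C@@H](OCc3ccccc3)[C@@H]2c1c(OCc3ccccc3)cc(OCc3ccccc3)c2c1O[C@H](c1ccc(OCc3ccccc3)c(OCc3ccccc3)c1)[C@H](OCc3ccccc3)C2 | intermediate
19 | catechin-(4α→8)-catechin-(4α→8)-catechin-(4α→8)-epicatechin (CNP0236700.7) | Oc1cc(O)c2c(c1)O[C@H](c1ccc(O)c(O)c1)[C@@H](O)[C@@H]2c1c(O)cc(O)c2c1O[C@H](c1ccc(O)c(O)c1)[C@@H](O)[C@@H]2c1c(O)cc(O)c2c1O[C@H](c1ccc(O)c(O)c1)[C@@H](O)[C@@H]2c1c(O)cc(O)c2c1O[C@H](c1ccc(O)c(O)c1)[C@H](O)C2 | target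

**Step count and risks**

Total step count: 13. Longest linear sequence: 9 steps (steps 3, 4 and 7 to 13 from (−)-epicatechin; equally steps 5 to 13 from (+)-catechin). The chalcone branch (steps 1 and 2) enters at step 11.

Steps most likely to fail:

Step 11. The tetra-alkoxyflavylium ion is a strongly stabilised, weak electrophile and the nucleophile has no free phenol, so the addition may be slow. The adduct may revert by ipso-protonation at C8. The ion pair may give poor facial selectivity at C4. The product may be arylated a second time at C8 of unit 1. The fallback takes unit 1 from the chiral pool, sets C4 by substrate control and blocks C8 of the electrophile with bromine, so that the electrophile cannot condense with itself and the trimer need not be used in excess. NBS (CH2Cl2, −78 °C to 0 °C) should brominate 10 at C8 to give (2R,3S,4S)-8-bromo-5,7-bis(benzyloxy)-2-[3,4-bis(benzyloxy)phenyl]-4-(2-ethoxyethoxy)chroman-3-ol F1. Me3SiOTf (cat., CH2Cl2, −78 °C) ionises F1 at C4, and C8 of unit 2 of 14 should attack anti to the 3-OH to give the 8-bromo nonadeca-O-benzyl tetramer F2 (bromine on C8 of unit 1, free 3-OH on unit 1, 4α bond). Hydrogenolysis (H2, Pd(OH)2 on carbon, Et3N, THF/MeOH/H2O, rt) then removes the bromine together with the nineteen benzyl groups. This fallback sets out from 10 and 14 and comes back to the route at 19, passing over steps 11 to 13.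

Step 12. The C3 borane lies β to the aryloxy oxygen O1 and may eliminate with opening of ring C, or hydride may be delivered to both faces of the enol ether. The fallback is a two-stage syn hydration through the enol ether epoxide. Dimethyldioxirane (acetone/CH2Cl2, −78 °C) should epoxidise 16 on the face opposite the C4 aryl group to give the 2,3-epoxyflavan tetramer F3. i-Bu2AlH (CH2Cl2, −78 °C), added to the crude epoxide, coordinates the epoxide oxygen, opens the C2–O bond and delivers hydride to C2 from the same face, as in the opening of glycal-type epoxides. This places H2 cis to the 3-oxygen, the same outcome as the hydroboration. The fallback sets out from 16 and comes back at 18.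

Step 2. The phenoxide of 2 is a vinylogous carboxylate, so the aldehyde may be too poor an electrophile for the enolate of 3 and the condensation may stall or give way to self-condensation of 3. The fallback is an acid-mediated condensation. Compounds 2 and 3 with HCl gas in EtOAc/AcOH at rt should condense through the enol of 3 and cyclise to 5,7-bis(benzyloxy)-2-[3,4-bis(benzyloxy)phenyl]chromenylium chloride F4. Stirring F4 with aqueous NaOAc in THF adds water at C2, opens ring C and gives the E-chalcone. The fallback sets out from 2 and 3 and comes back at 4.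

**Further compounds**

F1 | step 11 | (2R,3S,4S)-8-bromo-5,7-bis(benzyloxy)-2-[3,4-bis(benzyloxy)phenyl]-4-(2-ethoxyethoxy)chroman-3-ol | c1ccccc1COc1cc(OCc3ccccc3)c2c(c1Br)O[C@H](c1ccc(OCc3ccccc3)c(OCc3ccccc3)c1)[C@@H](O)[C@H]2OCCOCC
F2 | step 11 | 8-bromo nonadeca-O-benzyl catechin-(4α→8)-catechin-(4α→8)-catechin-(4α→8)-epicatechin (bromine on C8 of unit 1, free 3-OH on unit 1) | c1ccccc1COc1cc(OCc3ccccc3)c2c(c1Br)O[C@H](c1ccc(OCc3ccccc3)c(OCc3ccccc3)c1)[C@@H](O)[C@@H]2c1c(OCc3ccccc3)cc(OCc3ccccc3)c2c1O[C@H](c1ccc(OCc3ccccc3)c(OCc3ccccc3)c1)[C@@H](OCc3ccccc3)[C@@H]2c1c(OCc3ccccc3)cc(OCc3ccccc3)c2c1O[C@H](c1ccc(OCc3ccccc3)c(OCc3ccccc3)c1)[C@@H](OCc3ccccc3)[C@@H]2c1c(OCc3ccccc3)cc(OCc3ccccc3)c2c1O[C@H](c1ccc(OCc3ccccc3)c(OCc3ccccc3)c1)[C@H](OCc3ccccc3)C2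
F3 | step 12 | 2,3-epoxide of 16 (epoxide oxygen on the face opposite the C4 aryl group of unit 1) | c1ccccc1COc1cc(OCc3ccccc3)c2c(c1)O[C@@]4(c1ccc(OCc3ccccc3)c(OCc3ccccc3)c1)O[C@H]4[C@@H]2c1c(OCc3ccccc3)cc(OCc3ccccc3)c2c1O[C@H](c1ccc(OCc3ccccc3)c(OCc3ccccc3)c1)[C@@H](OCc3ccccc3)[C@@H]2c1c(OCc3ccccc3)cc(OCc3ccccc3)c2c1O[C@H](c1ccc(OCc3ccccc3)c(OCc3ccccc3)c1)[C@@H](OCc3ccccc3)[C@@H]2c1c(OCc3ccccc3)cc(OCc3ccccc3)c2c1O[C@H](c1ccc(OCc3ccccc3)c(OCc3ccccc3)c1)[C@H](OCc3ccccc3)C2
F4 | step 2 | 5,7-bis(benzyloxy)-2-[3,4-bis(benzyloxy)phenyl]chromenylium chloride | c1ccccc1COc1cc(OCc3ccccc3)c2ccc(-c4ccc(OCc3ccccc3)c(OCc3ccccc3)c4)[o+]c2c1.[Cl-]
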